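**Retrosynthetic overview**
1. Target ⇒ ring-A furfural + methylmalonic acid (Doebner–Knoevenagel, sets the E-alkene); ring A is bought as 4-bromofuran-2-carbaldehyde and joined to the chain by an sp3–sp2 Negishi coupling.
2. Key disconnection: the two C–O bonds of ring B, made in a formal [4+1] annulation of a conjugated ynone with a methylene ylide (oxirane C–O bond, then the ring-closing O–C2 bond under gold catalysis).
3. Ynone ⇒ acetylide of (S)-7-bromo-4-methylhept-1-yne + ethyl 4-(furan-3-yl)butanoate (ring C bought as 3-bromofuran).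
4. Bromoalkyne ⇒ (S)-citronellal: C1 is homologated to the alkyne and the C6=C7 alkene is cut to the C6 bromide; the only stereocentre comes from the chiral pool.
5. Ring order: C (bought, installed first) → B (built, key step) → A (bought, attached last).

Assumption: the target's stereocentre is S (CH2–furan B > chain to furan A > CH3 > H), which maps onto commercial (S)-citronellal (taken as ≥98% ee); that centre is never touched.

**Step 1**
Reactants: 1 3-bromofuran; 2 ethyl 4-bromobutanoate
Product: 4 ethyl 4-(furan-3-yl)butanoate, via (4-ethoxy-4-oxobutyl)zinc bromide 3 (not isolated)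
Conditions: 2, Zn dust, LiCl, THF, 50 °C; then 1, Pd(OAc)2 (2 mol%), SPhos (4 mol%), 25 → 50 °C
Reagents that add atoms: none
Why: Negishi cross-coupling; LiCl-assisted zinc insertion into the primary C–Br bond spares the ester, and zerovalent palladium/SPhos couples the alkylzinc at C3 of the furan faster than β-hydride elimination.

**Step 2**
Reactants: 5 (S)-citronellal [(3S)-3,7-dimethyloct-6-enal]
Product: 6 (4S)-4,8-dimethylnon-7-en-1-yne
Conditions: dimethyl (1-diazo-2-oxopropyl)phosphonate, K2CO3, MeOH, 0 °C → rt
Reagents that add atoms: dimethyl (1-diazo-2-oxopropyl)phosphonate, COP(=O)(OC)C(=[N+]=[N-])C(C)=O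
Why: Seyferth–Gilbert homologation (Ohira–Bestmann variant) turns the aldehyde into the terminal alkyne; the stereocentre is β to the carbonyl, cannot enolise, and enters the route here unchanged.

**Step 3**
Reactants: 6 (4S)-4,8-dimethylnon-7-en-1-yne
Product: 8 (4S)-4-methylhept-6-yn-1-ol, via (4S)-4-methylhept-6-ynal 7 (not isolated)
Conditions: O3, CH2Cl2/MeOH 4:1, −78 °C (Sudan red 7B end-point); then NaBH4, −78 → 0 °C
Reagents that add atoms: ozone, [O-][O+]=O
Why: Ozonolysis with reductive work-up; the electron-rich trisubstituted alkene reacts far faster with ozone than the terminal alkyne, and borohydride reduces the peroxidic products and aldehyde 7 to the primary alcohol.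

**Step 4**
Reactants: 8 (4S)-4-methylhept-6-yn-1-ol
Product: 9 (4S)-7-bromo-4-methylhept-1-yne
Conditions: CBr4, PPh3, CH2Cl2, 0 °C
Reagents that add atoms: carbon tetrabromide, BrC(Br)(Br)Br
Why: Appel reaction; SN2 displacement of the alkoxyphosphonium by bromide at a primary carbon under neutral conditions leaves the alkyne and the remote stereocentre alone.

**Step 5**
Reactants: 9 (4S)-7-bromo-4-methylhept-1-yne; 4 ethyl 4-(furan-3-yl)butanoate
Product: 11 (8S)-11-bromo-1-(furan-3-yl)-8-methylundec-5-yn-4-one, via [(4S)-7-bromo-4-methylhept-1-yn-1-yl]lithium 10 (not isolated)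
Conditions: 9, n-BuLi, THF, −78 °C; BF3·OEt2, −78 °C; then 4, −78 °C; aq NH4Cl
Reagents that add atoms: none
Why: BF3-promoted acylation of a lithium acetylide by an ester (ynone synthesis); the boron-bound tetrahedral adduct survives at −78 °C so only mono-addition occurs, and the primary bromide and the furan are inert at this temperature.

**Step 6**
Reactants: 11 (8S)-11-bromo-1-(furan-3-yl)-8-methylundec-5-yn-4-one
Product: 13 2-[(2S)-5-bromo-2-methylpentyl]-4-[3-(furan-3-yl)propyl]furan, via 2-alkynyloxirane 12 (not isolated)
Conditions: Me3S+ BF4− (1.1 equiv), n-BuLi (1.05 equiv), THF, −10 °C; 11, −78 → 0 °C; N2 sparge; then MeOH (5 equiv), (Ph3P)AuNTf2 (5 mol%), 40 °C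
Reagents that add atoms: trimethylsulfonium tetrafluoroborate, C[S+](C)C.F[B-](F)(F)F
Why: Proposed new method: a one-flask formal [4+1] furan annulation of a conjugated ynone with a methylene ylide under relay catalysis by cationic monovalent gold; the unstabilised sulfonium methylide (limiting, iodide-free) adds 1,2 to the very electrophilic ynone carbonyl faster than it can alkylate the primary bromide, and the betaine closes to oxirane 12 (first C–O bond); after the dimethyl sulfide is purged, the gold π-acid activates the alkyne, methanol opens the oxirane at the tertiary propargylic carbon, the freed primary hydroxyl adds 5-endo-dig to the distal alkyne carbon (second, ring-forming C–O bond), and protodeauration with loss of methanol aromatises to the 2,4-disubstituted furan, with the alkyne substituent at C2 and the acyl substituent at C4; the closest known reaction types are the Corey–Chaykovsky epoxidation of ketones, the separately run gold-catalysed cycloisomerisation of isolated 2-alkynyloxiranes to furans, and the [4+1] annulation of enones with sulfur ylides to dihydrofurans; the oxirane centre is destroyed on aromatisation and the remote (S) centre is untouched.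

**Step 7**
Reactants: 13 2-[(2S)-5-bromo-2-methylpentyl]-4-[3-(furan-3-yl)propyl]furan; 14 4-bromofuran-2-carbaldehyde
Product: 16 4-[(4S)-5-{4-[3-(furan-3-yl)propyl]furan-2-yl}-4-methylpentyl]furan-2-carbaldehyde, via alkylzinc bromide 15 (not isolated)
Conditions: 13, Zn dust, LiCl, THF, 50 °C; then 14, Pd(OAc)2 (2 mol%), SPhos (4 mol%), THF, 25 °C
Reagents that add atoms: none
Why: Negishi sp3–sp2 cross-coupling; the alkylzinc bromide does not add to the aldehyde, and zerovalent palladium/SPhos couples it at C4 of the bromofuran, three carbons away from the stereocentre.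

**Step 8**
Reactants: 16 4-[(4S)-5-{4-[3-(furan-3-yl)propyl]furan-2-yl}-4-methylpentyl]furan-2-carbaldehyde; 17 methylmalonic acid
Product: 19 (2E)-3-{4-[(4S)-5-{4-[3-(furan-3-yl)propyl]furan-2-yl}-4-methylpentyl]furan-2-yl}-2-methylprop-2-enoic acid (the target), via β-hydroxy diacid 18 (not isolated)
Conditions: pyridine, piperidine (0.2 equiv), 95 °C; cold aq citric acid work-up
Reagents that add atoms: none
Why: Doebner-modified Knoevenagel condensation; amine-catalysed aldol addition gives 18, whose anti-periplanar decarboxylative dehydration gives the conjugated acid with the carboxyl trans to the furan (E), the thermodynamically preferred geometry, under base that the three furans tolerate.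

**Compound list**
1 | 3-bromofuran | Brc1ccoc1 | starting material
2 | ethyl 4-bromobutanoate | CCOC(=O)CCCBr | starting material
3 | (4-ethoxy-4-oxobutyl)zinc bromide | CCOC(=O)CCC[Zn]Br | intermediate
4 | ethyl 4-(furan-3-yl)butanoate | CCOC(=O)CCCc1ccoc1 | intermediate
5 | (S)-citronellal, (3S)-3,7-dimethyloct-6-enal | CC(C)=CCC[C@H](C)CC=O | starting material
6 | (4S)-4,8-dimethylnon-7-en-1-yne | CC(C)=CCC[C@H](C)CC#C | intermediate
7 | (4S)-4-methylhept-6-ynal | O=CCC[C@H](C)CC#C | intermediate
8 | (4S)-4-methylhept-6-yn-1-ol | OCCC[C@H](C)CC#C | intermediate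
9 | (4S)-7-bromo-4-methylhept-1-yne | BrCCC[C@H](C)CC#C | intermediate
10 | [(4S)-7-bromo-4-methylhept-1-yn-1-yl]lithium | BrCCC[C@H](C)CC#C[Li] | intermediate
11 | (8S)-11-bromo-1-(furan-3-yl)-8-methylundec-5-yn-4-one | BrCCC[C@H](C)CC#CC(=O)CCCc1ccoc1 | intermediate
12 | 2-[(4S)-7-bromo-4-methylhept-1-yn-1-yl]-2-[3-(furan-3-yl)propyl]oxirane (both epimers at the oxirane carbon) | BrCCC[C@H](C)CC#CC1(CCCc2ccoc2)CO1 | intermediate
13 | 2-[(2S)-5-bromo-2-methylpentyl]-4-[3-(furan-3-yl)propyl]furan | BrCCC[C@H](C)Cc1cc(CCCc2ccoc2)co1 | intermediate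
14 | 4-bromofuran-2-carbaldehyde | O=Cc1cc(Br)co1 | starting material
15 | [(4S)-5-{4-[3-(furan-3-yl)propyl]furan-2-yl}-4-methylpentyl]zinc bromide | Br[Zn]CCC[C@H](C)Cc1cc(CCCc2ccoc2)co1 | intermediate
16 | 4-[(4S)-5-{4-[3-(furan-3-yl)propyl]furan-2-yl}-4-methylpentyl]furan-2-carbaldehyde | O=Cc1cc(CCC[C@H](C)Cc2cc(CCCc3ccoc3)co2)co1 | intermediate
17 | methylmalonic acid (2-methylpropanedioic acid) | CC(C(=O)O)C(=O)O | starting material
18 | 2-[hydroxy(4-{(4S)-5-[4-(3-(furan-3-yl)propyl)furan-2-yl]-4-methylpentyl}furan-2-yl)methyl]-2-methylpropanedioic acid (both carbinol epimers) | OC(c1cc(CCC[C@H](C)Cc2cc(CCCc3ccoc3)co2)co1)C(C)(C(=O)O)C(=O)O | intermediate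
19 | (2E)-3-{4-[(4S)-5-{4-[3-(furan-3-yl)propyl]furan-2-yl}-4-methylpentyl]furan-2-yl}-2-methylprop-2-enoic acid (CNP0088458.1) | C/C(=C\c1cc(CCC[C@H](C)Cc2cc(CCCc3ccoc3)co2)co1)C(=O)O | target

**Step count**
Total: 8 steps. Longest linear sequence: 7 steps (5 → 6 → 8 → 9 → 11 → 13 → 16 → 19); step 1 is the only side branch.

**Three steps most likely to fail**

Step 6 (the proposed annulation). The ylide may attack the primary bromide or enolise the ynone, and residual sulfide may slow the gold catalyst. The fallback uses only known reactions, sets out from ester 4 (together with bromoalkyne 9) and comes back to the route at furan 13, bypassing ynone 11. Ester 4 is homologated with chloromethyllithium (ICH2Cl, MeLi·LiBr, THF, −78 °C) to 1-chloro-5-(furan-3-yl)pentan-2-one F1. Lithium acetylide 10 (from 9 and n-BuLi) is added to the ketone of F1 at −78 °C to give (8S)-11-bromo-4-(chloromethyl)-1-(furan-3-yl)-8-methylundec-5-yn-4-ol F2. K2CO3 in MeOH closes F2 to oxirane 12, which is isolated this time, and 12 is cycloisomerised with (Ph3P)AuCl/AgOTf in CH2Cl2/MeOH to 13.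

Step 5 (ynone from the ester). Over-addition or incomplete acylation under BF3 is possible. The fallback sets out from 4 and comes back at 11. Ester 4 is treated with MeNH(OMe)·HCl and i-PrMgCl (THF, −20 °C) to give N-methoxy-N-methyl-4-(furan-3-yl)butanamide F3. Lithium acetylide 10 is added to F3 without Lewis acid (THF, −78 → 0 °C); the chelated tetrahedral adduct collapses to ynone 11 only on work-up.

Step 7 (Negishi coupling). Zinc insertion into 13 may be sluggish, and the β-bromofuran aldehyde 14 is a slow oxidative-addition partner. The fallback sets out from 13 and comes back at 16 by a radical cross-electrophile coupling in place of an organozinc: 13 and 14 with Ir[dF(CF3)ppy]2(dtbbpy)PF6 (1 mol%), NiCl2·glyme/dtbbpy (5 mol%), (Me3Si)3SiH, Na2CO3, DME, blue LEDs, 25 °C. Silyl-radical bromine abstraction from 13 gives the primary alkyl radical, which nickel joins to the aryl bromide; the aldehyde is tolerated. New compounds on this way: none F0.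

**Further compounds**
F1 | step 6 | 1-chloro-5-(furan-3-yl)pentan-2-one | ClCC(=O)CCCc1ccoc1
F2 | step 6 | (8S)-11-bromo-4-(chloromethyl)-1-(furan-3-yl)-8-methylundec-5-yn-4-ol (both carbinol epimers) | BrCCC[C@H](C)CC#CC(O)(CCl)CCCc1ccoc1
F3 | step 5 | N-methoxy-N-methyl-4-(furan-3-yl)butanamide | CON(C)C(=O)CCCc1ccoc1
F0 | step 7 | none | none
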